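The numbers of this flask stand for no real mixture.

From Saturday's to Monday's the step that eats target speeds up 56 times and the step that makes it 12 times, so warmth favours the loss.

the same everywhere: substrate 0.044 M; gas 14 mM (held); time 80 min

| flask | temperature |
|---|---|
| Saturday's | −20 °C |
| Monday's | 20 °C |
| Sunday's | 0 °C |

    gas ⇌ partner, rate k1*(csat - [partner]) (k1 = 0.013 s⁻¹, csat = 14 mM)
    crystals ⇌ target, rate k2*(cs2 - [target]) while solid is left; crystals form when [target] > cs2 (cs2 = 3.7 mM, k2 = 0.015 s⁻¹)
    substrate + target → side product (k3 = 0.027 M⁻¹ s⁻¹, Ea3 = 62.0 kJ mol⁻¹)
    substrate + partner ⇌ target (K4 = 1800 M⁻¹, k4 = 1.2 M⁻¹ s⁻¹, Ea4 = 38.0 kJ mol⁻¹, ΔH4 = −90.0 kJ mol⁻¹)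
    (constants at 0 °C)

- the flask with the highest amount of target, in percent of the substrate charged ("all alike" if they lie within 1.5 percentage points) (Saturday's / Monday's / Sunday's / all alike)
- final target, as a percentage of the substrate charged, in Saturday's
- final target, as a percentage of the substrate charged, in Monday's
- final target, as a percentage of the substrate charged, in Sunday's

- in percentages every species weighs as the substrate in it: one side product counts as two
- for target the crystals are counted in
- as a solid, counted per litre of solution: crystals
- at the start none of partner is dissolved
- the constants hold at 0 °C; other temperatures follow from the activation energies and enthalpies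

I turn the constants into times. Dissolved partner lasts 18.9 s against the charged substrate at Sunday's constant, shorter than the 76.9 s the gas needs to refill it. So in Sunday's and the warmer Monday's gas uptake is the rate-limiting step, and the charge takes up its partner in about 4.03 min, a small part of the run.

After that, crystals hold dissolved target near its solubility and partner stands near saturation. The balance of the step to target then leaves standing substrate: solubility over the equilibrium constant times saturation. That is 2.19 mM in Monday's and 0.147 mM in Sunday's.

But does that balance keep up? In Monday's it resets in about 0.317 min, shorter than the uptake, so I accept it. This pool meets dissolved target, and each event takes one substrate and one target, two shares of charge. The time in which this steady pace would carry the whole charge into side product is the charge over twice the rate of the side step. I call it the drain time: 260 min in Monday's, against 417 h in Sunday's. The side step's constant is carried to Monday's through the shift of the equilibrium constant, raised to the ratio of activation energy to enthalpy.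

So Monday's keeps 64.2 % as target? I doubt it: the first minutes are not steady. To pass target into crystals at the gas's pace, dissolved target must stand 12.1 mM above solubility, reaching 15.8 mM, while substrate is plentiful. Taking substrate and target each at half of their top values during the uptake, a rough guess, Monday's loses 33.3 % early and Sunday's 5.17 %.

My reckoning gives 99.4 % for Saturday's, 32.5 % for Monday's and 94.2 % for Sunday's, with Saturday's highest.

The forecast names Saturday's, with 98.4 %, 34 % and 90.5 % in that order, on the ground that in the warm flask “the faster side reaction keeps eating the crystals”. Its Sunday's figure stands below mine.

The flasks end at 98.5 % for Saturday's, 32.6 % for Monday's and 91.4 % for Sunday's, so Saturday's holds the most target. In Monday's, substrate stands at 4.67 % at 40.0 min and 4.67 % at 80.0 min, while side product climbs from 48.9 % to 62.7 %; the drain time of 260 min gives 15.4 % of the charge for that stretch. Sunday's drain time of 417 h gives 2.88 % from 80.0 min to 800 min, and side product in Sunday's moves from 8.24 % to 11.1 %.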